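## Structural features

The target is a 6β-acetoxy-7-oxolabdane. A trans-decalin (rings A and B, 5α-H, 10β-methyl) carries at C9 the spiro atom of a tetrahydrofuran (ring C: O, C9, C11, C12, C13), and C13 is in turn the spiro atom of a 2,3-dihydrofuran (ring D: C13, C14=C15, O, C16). There are six stereocentres. C5, C6, C8, C9 and C10 sit around ring B; C13 is tied to them only through the ring C oxygen. C9 and C13 are fully substituted ether carbons, and C9 stands next to the quaternary C10. The 6β-acetate is axial and syn-axial to the C10 and C4β methyls, so it cannot come from electrophilic attack on a C7 enolate, which would arrive from the α face. The 8α-methyl is equatorial and is the stable epimer next to the ketone. Fragile groups: the ring D enol ether with its allylic, doubly oxygenated C13 (acid opens ring C and aromatises ring D), the α-acetoxy ketone (base-induced acyl migration or epimerisation at C6), and the β-alkoxy ketone C7/C9 (β-elimination of the ring C oxygen). The real difficulty is to join C9 and C13 through one oxygen with the 9α-O, 13R relationship while the C6/C7 oxygenation is carried along. The key step uses the fact that the ring C oxygen spans C9 and C13 with C8 and C16 cis across ring C and with oxygen on C16. That is the pattern left when one oxygen is inserted between the inner carbons of the 1,5-diene C8=C9–C11–C12–C13=C16, whose C8=C9 bond is the enone of the C7 ketone.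

## Logic of the disconnections

22 ⇒ 21. The C14=C15 enol ether is traced back to a C15 methyl acetal by adding methanol across it. The acid-labile enol ether is thus made last; the forward step must eliminate methanol without protic acid.

21 ⇒ 20 ⇒ 19. The C8–H bond is traced back to a C8=C17 methylene and this to a tertiary C8 hydroxyl. The hydroxyl is the one the ring-forming step leaves behind. C9 has no hydrogen, so dehydration can only go to C17. The forward reduction must deliver the equatorial 8α-methyl.

19 ⇒ 18. The O–C15 bond of ring D is cut to a C16 hydroxyl and a C15 dimethyl acetal. Ring D then costs no redox step; the forward step needs only mild acid.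

18 ⇒ 17. Both C–O bonds of ring C (O–C9 and O–C13) are cut together with the C8–O and C16–O bonds, which gives a 1,5-diene. One operation then builds ring C, three stereocentres and the C16 oxygen. The forward step demands attack on the enone first and from the α face.

17 ⇒ 12 + 15. The C12–C13 bond is cut between an sp3 and an sp2 carbon. The side chain then arrives complete, after all oxidations of ring B are done. The forward coupling must tolerate the enone and the α-acetoxy ketone.

15 ⇒ 13. The acetal is traced back to the primary alcohol; the forward oxidation must not move the β,γ double bond into conjugation.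

12 ⇒ 11 ⇒ 10. Iodide from alcohol from silyl ether: simple interchange of the C12 group, under conditions that leave the acetate alone.

10 ⇒ 8 (through 9). The C7 carbonyl and the C8=C9 bond are traced back to a C7=C8 alkene, an oxidative allylic transposition. This keeps C7 free of a ketone while C6 is being set. The forward step must bring oxygen to C7 from the α face and take hydrogen from C9.

8 ⇒ 7 ⇒ 6. The axial C6–O stereocentre is traced back to a C6 ketone. Hydride attack from the open α face is the reliable source of a 6β-oxygen.

6 ⇒ 5 ⇒ 4 ⇒ 3. The C6 carbonyl goes back to the allylic methylene of the Δ7 alkene, the Δ7 alkene to the exocyclic isomer, and that to the tertiary C8 alcohol. Each forward step has one preferred site.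

3 ⇒ 2 ⇒ 1. Silyl ether from diol from lactone. C5, C9 (temporarily) and C10 come from the chiral pool.

## Other disconnections considered

Alternative 1: The cut is C8–C9 (ring B). In the forward step a Lewis acid ionises the C9 methyl ketal of the seco compound A2, and the tethered C7 silyl enol ether attacks the cyclic oxocarbenium ion through C8 to give A1. In its favour: ring C and C13 are made beforehand, so C13 does not depend on the order in which two alkenes react. C8 arrives at the right oxidation level, which spares the dehydration and reduction of the chosen plan; on this point the alternative is better. The closure is an allowed 6-(enolendo)-exo-trig mode. Against it: the new bond joins a tertiary carbon to a tetrasubstituted oxocarbenium carbon beside the quaternary C10. The face of attack at C9 is not obviously biased towards the 9α-oxygen. A1 has no C6 oxygen, and later oxygenation of the C7 enolate would come from the α face and give the 6α epimer. C5 and C10 of A2 must be made without the chiral pool. Overall the mechanism is sound but more congested at the bond being formed than the permanganate addition, and the count of steps should be clearly higher.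

Alternative 2: The cut is C13–C14 (ring D). In the forward step the rhodium carbenoid from diazoacetate A4 (Rh2(OAc)4) inserts into the C13–H bond and gives spiro lactone A3. In its favour: the C–H bond is activated by the ring C oxygen, five-membered insertion is the preferred mode, and it proceeds with retention. If the C13–H configuration is in hand, the quaternary C13 is as secure as in the chosen plan or more so. The C8 methyl is already in place. Against it: the cis relationship across ring C must still be made in an earlier step. The carbenoid can also attack the ring C oxygen (oxonium ylide) or the Δ6 alkene. After A3 the lactone must be reduced and dehydrated beside other carbonyl groups, and the Δ6 alkene must become the 6β-acetoxy 7-ketone, where syn-dihydroxylation from the open face gives the 6α-oxygen. The chosen plan makes C9, C13 and C8 oxygenation in one step and carries C6/C7 from the start, so it should be shorter by several steps.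

Alternative 3: The cut is C6–C7 (ring B). In the forward step the aldehyde of seco compound A6, activated by MeAlCl2, undergoes a type 2 carbonyl-ene reaction with the isopropenyl group to give A5. In its favour: the closed, chair-like ene transition state places the new hydroxyl axial, so the difficult 6β-oxygen is set directly. On this point it is better than the oxidation, reduction and acetylation of the chosen plan. The new bond lies far from any quaternary centre, and the C8 methylene is a handle for C7 oxidation. Against it: A6 holds a tertiary allylic ether at C9 that the Lewis acid can ionise, and a hindered aldehyde that can epimerise at C5. Ring A with C5, C10 and C9 must be built enantioselectively from scratch. After A5, C7 oxidation, C8 reduction, acetylation and ring D closure remain. On mechanism the two plans are comparably credible; on step economy the chosen plan should win because it takes C5 and C10 from sclareolide.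

Key step: step 13

Remark on the chemistry: α-face syn addition to C8=C9 and a cis-2,5 ring require 8α-OH, 9α-O and 13R in 18, which is what is drawn; 17 and 18 are therefore used without change. The C6 acetate and the C15 dimethyl acetal of 17 are kept because they leave no free alcohol or aldehyde for permanganate. C15 of 19–21 is an inconsequential mixture of epimers.

## Steps

Step 1
Reactants: 1 (+)-sclareolide
Product: 2 13,14,15,16-tetranorlabdane-8α,12-diol
Conditions: LiAlH4, THF, 0 °C → reflux; aq. NaOH work-up
Reagents that add atoms: none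
Why: Hydride reduction of the lactone to the 1,4-diol; no stereocentre is touched.

Step 2
Reactants: 2 13,14,15,16-tetranorlabdane-8α,12-diol
Product: 3 12-(tert-butyldimethylsilyloxy)-13,14,15,16-tetranorlabdan-8α-ol
Conditions: TBSCl, imidazole, CH2Cl2, 0 °C → rt
Reagents that add atoms: tert-butyldimethylsilyl chloride, C[Si](C)(Cl)C(C)(C)C
Why: Selective silylation of the primary hydroxyl; the tertiary 8α-hydroxyl is too hindered to react.

Step 3
Reactants: 3 12-(tert-butyldimethylsilyloxy)-13,14,15,16-tetranorlabdan-8α-ol
Product: 4 12-(tert-butyldimethylsilyloxy)-13,14,15,16-tetranorlabd-8(17)-ene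
Conditions: SOCl2, pyridine, CH2Cl2, −78 °C
Reagents that add atoms: none
Why: E2 elimination of the chlorosulfite; the equatorial 8α leaving group has an anti-periplanar hydrogen only on C17, so the exocyclic alkene should form, and the cold basic medium avoids a C8 cation that the C12 oxygen could trap.

Step 4
Reactants: 4 12-(tert-butyldimethylsilyloxy)-13,14,15,16-tetranorlabd-8(17)-ene
Product: 5 12-(tert-butyldimethylsilyloxy)-13,14,15,16-tetranorlabd-7-ene
Conditions: chloro[N,N'-bis(3,5-di-tert-butylsalicylidene)-1,2-cyclohexanediaminato]cobalt (trivalent cobalt, 3 mol %), PhSiH3 (6 mol %), benzene, 22 °C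
Reagents that add atoms: none
Why: Cobalt hydride hydrogen-atom-transfer isomerisation of a 1,1-disubstituted alkene by one position: H adds to C17, and the tertiary C8 radical should return a hydrogen from the open C7 methylene, not from C9–H beside the quaternary C10; no cation is formed.

Step 5
Reactants: 5 12-(tert-butyldimethylsilyloxy)-13,14,15,16-tetranorlabd-7-ene
Product: 6 12-(tert-butyldimethylsilyloxy)-13,14,15,16-tetranorlabd-7-en-6-one
Conditions: CrO3, 3,5-dimethylpyrazole, CH2Cl2, −20 °C
Reagents that add atoms: chromium trioxide, O=[Cr](=O)=O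
Why: Allylic oxidation; C6 is the only allylic methylene of the Δ7 alkene and gives the conjugated enone, and the silyl ether is inert.

Step 6
Reactants: 6 12-(tert-butyldimethylsilyloxy)-13,14,15,16-tetranorlabd-7-en-6-one
Product: 7 12-(tert-butyldimethylsilyloxy)-13,14,15,16-tetranorlabd-7-en-6β-ol
Conditions: NaBH4, CeCl3·7H2O, MeOH, −20 → 0 °C
Reagents that add atoms: none
Why: Luche 1,2-reduction; the β face of C6 is screened by the syn-axial C10 and C4β methyls, so hydride should enter from the α face and set the axial 6β-hydroxyl.

Step 7
Reactants: 7 12-(tert-butyldimethylsilyloxy)-13,14,15,16-tetranorlabd-7-en-6β-ol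
Product: 8 6β-acetoxy-12-(tert-butyldimethylsilyloxy)-13,14,15,16-tetranorlabd-7-ene
Conditions: Ac2O, DMAP, Et3N, CH2Cl2, 40 °C
Reagents that add atoms: acetic anhydride, CC(=O)OC(C)=O
Why: DMAP-catalysed acylation of a hindered axial allylic alcohol; the acetate also removes any hydroxyl direction of the next step towards the β face.

Step 8
Reactants: 8 6β-acetoxy-12-(tert-butyldimethylsilyloxy)-13,14,15,16-tetranorlabd-7-ene
Product: 10 6β-acetoxy-12-(tert-butyldimethylsilyloxy)-13,14,15,16-tetranorlabd-8-en-7-one, via 7α-hydroperoxide 9 (not isolated)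
Conditions: O2, tetraphenylporphyrin (cat.), visible light, Ac2O, pyridine, DMAP (cat.), CH2Cl2, 0 °C → rt
Reagents that add atoms: dioxygen, O=O
Why: Schenck ene reaction followed in the same flask by Kornblum–DeLaMare-type dehydration of the peracetate; singlet oxygen should approach the α face (β face screened by the C10 methyl and the 6β-acetate), bond to C7 and take the axial 9α-H, and the secondary hydroperoxide then gives the C7 ketone, so the C7 centre of 9 is lost again.

Step 9
Reactants: 10 6β-acetoxy-12-(tert-butyldimethylsilyloxy)-13,14,15,16-tetranorlabd-8-en-7-one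
Product: 11 6β-acetoxy-12-hydroxy-13,14,15,16-tetranorlabd-8-en-7-one
Conditions: HF·pyridine, pyridine, THF, 0 °C → rt
Reagents that add atoms: none
Why: Fluoride desilylation under buffered conditions that should leave the α-acetoxy enone untouched.

Step 10
Reactants: 11 6β-acetoxy-12-hydroxy-13,14,15,16-tetranorlabd-8-en-7-one
Product: 12 6β-acetoxy-12-iodo-13,14,15,16-tetranorlabd-8-en-7-one
Conditions: I2, PPh3, imidazole, CH2Cl2, 0 °C
Reagents that add atoms: iodine, [I][I]
Why: Appel-type iodination of a primary alcohol through the alkoxyphosphonium salt; neutral conditions suit the enone and the acetate.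

Step 11
Reactants: 13 3-bromo-3-buten-1-ol
Product: 15 2-bromo-4,4-dimethoxybut-1-ene, via 3-bromobut-3-enal 14 (not isolated)
Conditions: Dess–Martin periodinane, CH2Cl2, 0 °C; then HC(OMe)3, PPTS (cat.), MeOH, rt
Reagents that add atoms: trimethyl orthoformate, COC(OC)OC
Why: Dess–Martin oxidation and immediate acid-catalysed acetalisation; the β,γ-unsaturated aldehyde is not isolated, so that it has no time to move into conjugation.

Step 12
Reactants: 12 6β-acetoxy-12-iodo-13,14,15,16-tetranorlabd-8-en-7-one; 15 2-bromo-4,4-dimethoxybut-1-ene
Product: 17 6β-acetoxy-7-oxolabda-8,13(16)-dien-15-al dimethyl acetal, via alkylzinc iodide 16 (not isolated)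
Conditions: Zn dust (activated), LiCl, THF, 30 °C; then 15, Pd(PPh3)4 (zerovalent palladium, 5 mol %), THF, 40 °C
Reagents that add atoms: none
Why: Zinc insertion into the primary iodide and Negishi sp3–sp2 coupling with the bromoalkene forms C12–C13; alkylzinc halides do not add to ketones, enones or esters, and the acetal is inert.

Step 13
Reactants: 17 6β-acetoxy-7-oxolabda-8,13(16)-dien-15-al dimethyl acetal
Product: 18 (13R)-6β-acetoxy-8α,16-dihydroxy-9α,13-epoxy-7-oxolabdan-15-al dimethyl acetal
Conditions: KMnO4 (1.5 equiv, 0.4 M in H2O), AcOH (3 equiv), acetone, −30 → −10 °C; filtration through Celite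
Reagents that add atoms: potassium permanganate, [K+].[O-][Mn](=O)(=O)=O
Why: Permanganate should add [3+2] to the electron-poor C8=C9 bond from the α face and give a cyclic manganate ester of pentavalent manganese with new C8–O and C9–O bonds. After oxidation to hexavalent manganese by more permanganate, the Mn=O and Mn–O(C9) unit adds [3+2] to C13=C16 five atoms away, the C9 oxygen bonding to C13 and an oxo oxygen to C16; hydrolysis then frees 18. The closest known reaction is the permanganate oxidative cyclisation of 1,5-dienes and 1,5-dienoates to cis-2,5-bis(hydroxyalkyl)tetrahydrofurans. Ring C closes in a 5-exo mode by intramolecular syn addition through a bicyclic manganate diester, so both ring C–O bonds come from one oxygen. C8 and C9 are set by α-face syn addition, which the axial C10 methyl and the 6β-acetate enforce. C13 is set by the bicyclic transition state, which holds the C9–C8 and C13–C16 bonds on the same side of the forming ring and so gives 13R whichever face the flexible chain offers. The step needs the enone to react before the 1,1-disubstituted alkene, because otherwise C13 would be fixed without control; the preference of permanganate for conjugated electron-poor alkenes and the low temperature are relied on for this. The acetate, the acetal, the tertiary α-ketol and the primary alcohol should survive the buffered cold conditions.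

Step 14
Reactants: 18 (13R)-6β-acetoxy-8α,16-dihydroxy-9α,13-epoxy-7-oxolabdan-15-al dimethyl acetal
Product: 19 (13R)-6β-acetoxy-8α-hydroxy-15-methoxy-9α,13:15,16-diepoxylabdan-7-one (C15 epimers)
Conditions: PPTS (10 mol %), 4 Å molecular sieves, CH2Cl2, rt
Reagents that add atoms: none
Why: Acid-catalysed transacetalisation; the C16 hydroxyl closes the five-membered ring D on the C15 oxocarbenium ion, while the tertiary C8 hydroxyl could only form a seven-membered ring.

Step 15
Reactants: 19 (13R)-6β-acetoxy-8α-hydroxy-15-methoxy-9α,13:15,16-diepoxylabdan-7-one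
Product: 20 (13R)-6β-acetoxy-15-methoxy-9α,13:15,16-diepoxylabd-8(17)-en-7-one
Conditions: Burgess reagent (MeO2C–N(−)–SO2–N(+)Et3), toluene, 60 °C
Reagents that add atoms: none
Why: Burgess dehydration by syn elimination of the sulfamate ester; C9 is quaternary and C7 is a carbonyl, so only the C17 hydrogens are available and the exocyclic enone should form.

Step 16
Reactants: 20 (13R)-6β-acetoxy-15-methoxy-9α,13:15,16-diepoxylabd-8(17)-en-7-one
Product: 21 (13R)-6β-acetoxy-15-methoxy-9α,13:15,16-diepoxylabdan-7-one (8α-methyl)
Conditions: [(Ph3P)CuH]6 (0.3 equiv), H2O (3 equiv), degassed benzene, rt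
Reagents that add atoms: none
Why: Conjugate reduction of the open exocyclic enone by copper hydride; the enolate should be protonated at C8 along the axial path anti to the axial C9–O bond (β face), which gives the equatorial 8α-methyl, also the stable epimer because an 8β-methyl would be syn-axial to the C10 methyl and the 6β-acetate.

Step 17
Reactants: 21 (13R)-6β-acetoxy-15-methoxy-9α,13:15,16-diepoxylabdan-7-one
Product: 22 (13R)-6β-acetoxy-9α,13:15,16-diepoxylabd-14-en-7-one (target)
Conditions: Me3SiOTf (1.5 equiv), i-Pr2NEt (3 equiv), CH2Cl2, −20 → 0 °C; aq. NaHCO3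
Reagents that add atoms: none
Why: Acetal-to-enol-ether elimination: Me3SiOTf ionises the C15 methoxy group to the cyclic oxocarbenium ion and the hindered amine removes H14, the only β-hydrogen; the hindered C7 ketone should enolise more slowly than the acetal ionises, and excess base protects the acid-labile product.

## Compound list

1 | (+)-sclareolide | C1C[C@@]3(C)OC(=O)C[C@@H]3[C@@]2(C)CCCC(C)(C)[C@H]12 | starting material
2 | 13,14,15,16-tetranorlabdane-8α,12-diol | C1C[C@@](C)(O)[C@H](CCO)[C@@]2(C)CCCC(C)(C)[C@H]12 | intermediate
3 | 12-(tert-butyldimethylsilyloxy)-13,14,15,16-tetranorlabdan-8α-ol | C1C[C@@](C)(O)[C@H](CCO[Si](C)(C)C(C)(C)C)[C@@]2(C)CCCC(C)(C)[C@H]12 | intermediate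
4 | 12-(tert-butyldimethylsilyloxy)-13,14,15,16-tetranorlabd-8(17)-ene | C1CC(=C)[C@H](CCO[Si](C)(C)C(C)(C)C)[C@@]2(C)CCCC(C)(C)[C@H]12 | intermediate
5 | 12-(tert-butyldimethylsilyloxy)-13,14,15,16-tetranorlabd-7-ene | C1C=C(C)[C@H](CCO[Si](C)(C)C(C)(C)C)[C@@]2(C)CCCC(C)(C)[C@H]12 | intermediate
6 | 12-(tert-butyldimethylsilyloxy)-13,14,15,16-tetranorlabd-7-en-6-one | O=C1C=C(C)[C@H](CCO[Si](C)(C)C(C)(C)C)[C@@]2(C)CCCC(C)(C)[C@H]12 | intermediate
7 | 12-(tert-butyldimethylsilyloxy)-13,14,15,16-tetranorlabd-7-en-6β-ol | O[C@@H]1C=C(C)[C@H](CCO[Si](C)(C)C(C)(C)C)[C@@]2(C)CCCC(C)(C)[C@H]12 | intermediate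
8 | 6β-acetoxy-12-(tert-butyldimethylsilyloxy)-13,14,15,16-tetranorlabd-7-ene | CC(=O)O[C@@H]1C=C(C)[C@H](CCO[Si](C)(C)C(C)(C)C)[C@@]2(C)CCCC(C)(C)[C@H]12 | intermediate
9 | 6β-acetoxy-7α-hydroperoxy-12-(tert-butyldimethylsilyloxy)-13,14,15,16-tetranorlabd-8-ene | CC(=O)O[C@@H]1[C@@H](OO)C(C)=C(CCO[Si](C)(C)C(C)(C)C)[C@@]2(C)CCCC(C)(C)[C@H]12 | intermediate (not isolated)
10 | 6β-acetoxy-12-(tert-butyldimethylsilyloxy)-13,14,15,16-tetranorlabd-8-en-7-one | CC(=O)O[C@@H]1C(=O)C(C)=C(CCO[Si](C)(C)C(C)(C)C)[C@@]2(C)CCCC(C)(C)[C@H]12 | intermediate
11 | 6β-acetoxy-12-hydroxy-13,14,15,16-tetranorlabd-8-en-7-one | CC(=O)O[C@@H]1C(=O)C(C)=C(CCO)[C@@]2(C)CCCC(C)(C)[C@H]12 | intermediate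
12 | 6β-acetoxy-12-iodo-13,14,15,16-tetranorlabd-8-en-7-one | CC(=O)O[C@@H]1C(=O)C(C)=C(CCI)[C@@]2(C)CCCC(C)(C)[C@H]12 | intermediate
13 | 3-bromo-3-buten-1-ol | OCCC(Br)=C | starting material
14 | 3-bromobut-3-enal | O=CCC(Br)=C | intermediate (not isolated)
15 | 2-bromo-4,4-dimethoxybut-1-ene | COC(OC)CC(Br)=C | intermediate
16 | alkylzinc iodide from 12 (C12–ZnI) | CC(=O)O[C@@H]1C(=O)C(C)=C(CC[Zn]I)[C@@]2(C)CCCC(C)(C)[C@H]12 | intermediate (not isolated)
17 | 6β-acetoxy-7-oxolabda-8,13(16)-dien-15-al dimethyl acetal | CC(=O)O[C@@H]1C(=O)C(C)=C(CCC(=C)CC(OC)OC)[C@@]2(C)CCCC(C)(C)[C@H]12 | intermediate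
18 | (13R)-6β-acetoxy-8α,16-dihydroxy-9α,13-epoxy-7-oxolabdan-15-al dimethyl acetal | CC(=O)O[C@@H]1C(=O)[C@@](C)(O)[C@]2(CC[C@](CO)(CC(OC)OC)O2)[C@@]2(C)CCCC(C)(C)[C@H]12 | intermediate
19 | (13R)-6β-acetoxy-8α-hydroxy-15-methoxy-9α,13:15,16-diepoxylabdan-7-one (C15 epimers) | CC(=O)O[C@@H]1C(=O)[C@@](C)(O)[C@]2(CC[C@]3(CC(OC)OC3)O2)[C@@]2(C)CCCC(C)(C)[C@H]12 | intermediate
20 | (13R)-6β-acetoxy-15-methoxy-9α,13:15,16-diepoxylabd-8(17)-en-7-one | CC(=O)O[C@@H]1C(=O)C(=C)[C@]2(CC[C@]3(CC(OC)OC3)O2)[C@@]2(C)CCCC(C)(C)[C@H]12 | intermediate
21 | (13R)-6β-acetoxy-15-methoxy-9α,13:15,16-diepoxylabdan-7-one (8α-methyl) | CC(=O)O[C@@H]1C(=O)[C@@H](C)[C@]2(CC[C@]3(CC(OC)OC3)O2)[C@@]2(C)CCCC(C)(C)[C@H]12 | intermediate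
22 | (13R)-6β-acetoxy-9α,13:15,16-diepoxylabd-14-en-7-one | CC(=O)O[C@@H]1C(=O)[C@@H](C)[C@]2(CC[C@]3(C=COC3)O2)[C@@]2(C)CCCC(C)(C)[C@H]12 | target

## Step count and least certain steps

Total: 17 steps. Longest linear sequence: 16 steps (steps 1–10 and 12–17 from 1); step 11 is the one-step branch from 13.

Step 13 (key step). The most likely failure is first attack of permanganate on the unhindered C13=C16 alkene instead of the hindered tetrasubstituted enone. C13 would then be set without facial control and half of the manganate esters could not reach the α face of C9; simple dihydroxylation or cleavage of the side chain would follow. Fallback, from 17 back to 19: peracid (m-chloroperbenzoic acid, NaHCO3) should epoxidise only the isolated alkene and give the 13,16-epoxide F1. Permanganate (or RuCl3/NaIO4) then meets the enone as the only alkene and should give the 8α,9α-diol F2 from the α face. Mild acid (PPTS) lets the 9α-hydroxyl open the epoxide at the tertiary C13 in a 5-exo mode with inversion, and the freed C16 hydroxyl closes onto the acetal to give 19. The price is that C13 is no longer controlled, so the C13 epimers must be separated.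

Step 8. The ene reaction may be slow at an alkene deactivated by the allylic acetate, and hydrogen may be taken from the C17 methyl instead of C9, which would place the new double bond exocyclic. Fallback, from 8 back to 10: epoxidation from the α face (m-chloroperbenzoic acid) to the 7α,8α-epoxide F3. Opening with Cp2TiCl (trivalent titanium, from Cp2TiCl2 and Mn) gives the exocyclic allylic alcohol F4. Dess–Martin oxidation gives the exocyclic enone F5. Rhodium hydride isomerisation (RhCl3·3H2O, EtOH, 60 °C) then moves the double bond into the ring to give 10.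

Step 4. Hydrogen return from C9 instead of C7 would give the tetrasubstituted Δ8 isomer, and the catalyst may stall on the hindered alkene. Fallback, from 4 back to 5: allylic hydroxylation with SeO2/t-BuOOH gives the 7α-alcohol F6. Reductive 1,3-transposition (o-nitrobenzenesulfonylhydrazide, PPh3, diethyl azodicarboxylate) then delivers hydrogen to C17 and places the double bond at C7=C8 without ambiguity.

Step 12. Zinc metal may reduce the α-acetoxy ketone (loss of the C6 acetate) during insertion. Fallback, from 15 and 12 back to 17, with reversed polarity so that the ring fragment never meets zinc metal: bromine–lithium exchange of 15 (t-BuLi, −78 °C) and ZnCl2 give the alkenylzinc chloride F7. This is coupled with iodide 12 under Pd2(dba)3 (zerovalent palladium), tricyclopentylphosphine and N-methylimidazole in THF/NMP.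

Step 16. Protonation of the enolate from the α face would give the axial 8β-methyl epimer; the β face is stereoelectronically preferred but flanked by two axial groups. Fallback, from 20 back to 21: heterogeneous hydrogenation (H2, palladium on carbon, EtOAc), which may give the 8β-methyl epimer F8, followed by equilibration through the enol with DBU in toluene to the equatorial 21. The equilibration must be watched for β-elimination of the ring C oxygen.

Step 17. The Lewis acid may silylate the C7 ketone as its enol ether or ionise the allylic C13–O bond of the product, which would open ring C and aromatise ring D. Fallback, from 21 back to 22: mild aqueous acid (AcOH, H2O, THF) gives the lactol F9, which is dehydrated under basic conditions (MsCl, Et3N, CH2Cl2, −20 °C → rt).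

## Further compounds

F1 | step 13 | 6β-acetoxy-13,16-epoxy-7-oxolabd-8-en-15-al dimethyl acetal (productive C13 epimer) | CC(=O)O[C@@H]1C(=O)C(C)=C(CC[C@@]3(CO3)CC(OC)OC)[C@@]2(C)CCCC(C)(C)[C@H]12
F2 | step 13 | 6β-acetoxy-8α,9α-dihydroxy-13,16-epoxy-7-oxolabdan-15-al dimethyl acetal | CC(=O)O[C@@H]1C(=O)[C@@](C)(O)[C@](O)(CC[C@@]3(CO3)CC(OC)OC)[C@@]2(C)CCCC(C)(C)[C@H]12
F3 | step 8 | 6β-acetoxy-7α,8α-epoxy-12-(tert-butyldimethylsilyloxy)-13,14,15,16-tetranorlabdane | CC(=O)O[C@@H]1[C@H]3O[C@@]3(C)[C@H](CCO[Si](C)(C)C(C)(C)C)[C@@]2(C)CCCC(C)(C)[C@H]12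
F4 | step 8 | 6β-acetoxy-12-(tert-butyldimethylsilyloxy)-13,14,15,16-tetranorlabd-8(17)-en-7α-ol | CC(=O)O[C@@H]1[C@@H](O)C(=C)[C@H](CCO[Si](C)(C)C(C)(C)C)[C@@]2(C)CCCC(C)(C)[C@H]12
F5 | step 8 | 6β-acetoxy-12-(tert-butyldimethylsilyloxy)-13,14,15,16-tetranorlabd-8(17)-en-7-one | CC(=O)O[C@@H]1C(=O)C(=C)[C@H](CCO[Si](C)(C)C(C)(C)C)[C@@]2(C)CCCC(C)(C)[C@H]12
F6 | step 4 | 12-(tert-butyldimethylsilyloxy)-13,14,15,16-tetranorlabd-8(17)-en-7α-ol | C1[C@@H](O)C(=C)[C@H](CCO[Si](C)(C)C(C)(C)C)[C@@]2(C)CCCC(C)(C)[C@H]12
F7 | step 12 | (4,4-dimethoxybut-1-en-2-yl)zinc chloride | COC(OC)CC(=C)[Zn]Cl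
F8 | step 16 | (13R)-6β-acetoxy-15-methoxy-9α,13:15,16-diepoxylabdan-7-one, 8β-methyl epimer | CC(=O)O[C@@H]1C(=O)[C@H](C)[C@]2(CC[C@]3(CC(OC)OC3)O2)[C@@]2(C)CCCC(C)(C)[C@H]12
F9 | step 17 | (13R)-6β-acetoxy-15-hydroxy-9α,13:15,16-diepoxylabdan-7-one (lactol) | CC(=O)O[C@@H]1C(=O)[C@@H](C)[C@]2(CC[C@]3(CC(O)OC3)O2)[C@@]2(C)CCCC(C)(C)[C@H]12
A1 | alternative 1 | 6-deoxy 9α,13-epoxy-7-ketone with C13 trimethylsilylethynyl and tert-butyldimethylsilyloxymethyl groups | C1C(=O)[C@@H](C)[C@]2(CC[C@](CO[Si](C)(C)C(C)(C)C)(C#C[Si](C)(C)C)O2)[C@@]2(C)CCCC(C)(C)[C@H]12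
A2 | alternative 1 | 8,9-seco precursor: ring C methyl ketal at C9 with the C7 trimethylsilyl enol ether | C/C=C(\O[Si](C)(C)C)C[C@H]1C(C)(C)CCC[C@]1(C)C1(OC)CC[C@](CO[Si](C)(C)C(C)(C)C)(C#C[Si](C)(C)C)O1
A3 | alternative 2 | Δ6 9α,13-epoxy-16,15-olide spiro lactone | C1=C[C@@H](C)[C@]2(CC[C@]3(CC(=O)OC3)O2)[C@@]2(C)CCCC(C)(C)[C@H]12
A4 | alternative 2 | Δ6 9α,13-epoxy-13-H tetrahydrofuran with the C16 diazoacetate | C1=C[C@@H](C)[C@]2(CC[C@@H](COC(=O)C=[N+]=[N-])O2)[C@@]2(C)CCCC(C)(C)[C@H]12
A5 | alternative 3 | 6β-hydroxy-8(17)-ene 9α,13-epoxy spiro ether | O[C@@H]1CC(=C)[C@]2(CC[C@](CO[Si](C)(C)C(C)(C)C)(C#C[Si](C)(C)C)O2)[C@@]2(C)CCCC(C)(C)[C@H]12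
A6 | alternative 3 | 6,7-seco aldehyde with the C9 isopropenyl group on ring C | O=C[C@H]1C(C)(C)CCC[C@]1(C)[C@]1(C(C)=C)CC[C@](CO[Si](C)(C)C(C)(C)C)(C#C[Si](C)(C)C)O1
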